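(The rate constants are invented; the run is a simulation.)

4 questions stand on 3 vessels given the same charge: which set-up ends highest in target, and how much target each one delivers.

- the set-up with the highest amount of target at the outlet or at the end, in percent of the substrate put in ("none" if the first two lie within 2 percentage points) (grey / green / red / none)
- amount of target at the outlet or at the end, in percent of the substrate put in, grey
- amount of target at the outlet or at the end, in percent of the substrate put in, green
- amount of target at the outlet or at the end, in percent of the substrate put in, red

all flasks: catalyst 5 mol%
- grey: substrate 0.0010 M (fed, over 16.0 s); time 20 s; a stirred flask in which substrate is dosed at a steady rate over 16.0 s without added volume, worked up at 20 s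
- green: substrate 0.0010 M; a single well-mixed tank run continuously and read at steady state, 20 s in it on average
- red: substrate 0.0010 M; time 20 s; everything together in a closed stirred flask, run for 20 s

    catalyst + other conformer → catalyst + isomer of the product (k1 = 78000 M⁻¹ s⁻¹)
    substrate ⇌ dormant form (K2 = 20, k2 = 0.051 s⁻¹)
    substrate → uncatalysed product (k3 = 0.041 s⁻¹)
    substrate + catalyst → catalyst + target (k4 = 29000 M⁻¹ s⁻¹)
    substrate ⇌ other conformer, settled at all times (K5 = 0.45)

- the stated concentrations are those of everything mixed, before any reaction; amounts are the same in each set-up
- the feed brings no volume worth counting
- run time (grey): 20 s

The catalyst comes back out of each step it enters, so c(catalyst) stays at 5.00 × 10⁻⁵ M and the steps on substrate are pseudo-first-order. The fast balance holds c(other conformer) at 0.45 times c(substrate), so the two form one pool. Per unit of substrate, the pool leaves to target at 1.45 s⁻¹, to isomer of the product at 1.76 s⁻¹, to uncatalysed product at 0.041 s⁻¹ and to dormant form at 0.051 s⁻¹. The return from dormant form, 0.00255 s⁻¹, is set aside. That gives 44.0 % as the target share, the target rate over the sum of the rates out of the pool.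

Grey and red look nearly the same, and they differ by the dosing. Each exit is first-order in the pool, so dosing changes the height of the pool but leaves the split as it was. The pool lasts about 0.440 s, which is shorter than the 4.00 s after the feed ends, so grey and red both end at the share by hand.

The green tank, at 20 s on average, keeps a standing pool of 2.15 % of the charge at its outlet. That leaves 43.1 % by hand, a gap of 0.95 percentage points, smaller than the margin of 2 points.

The forecast says none, with grey 44 %, green 43.1 % and red 44 %, on the ground that “Every channel is first-order in the pool, so dosing doesn't change selectivity”. Its green figure stands level with the one by hand.

The simulation gives none, with grey 44.0 %, green 43.1 % and red 44.0 %.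

Red stays at 44.0 % of target because of the balance between substrate and other conformer: the simulated red run without that balance gives 94.2 %. Striking the isomer rate from the target share gives 94.0 % for that run. The same share, with the washout of the tank taken off, gives 91.0 % for green without the balance, and the simulated green run reads 91.2 %.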